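**The limiting reagent.** The coupling partner is the reagent I watch in this flask: 1.02 M against 1.7 M of substrate makes it the limiting reagent, with a cap of 60.0% product, and it also decomposes on its own.

substrate 1.7 M (in portions, 3); coupling partner 1.02 M; precatalyst 24 mM; time 1.0 h; the portions of substrate follow each other after 80 s, the first at the start

    coupling partner + free catalyst → catalyst intermediate A (k1 = 71.7 L mol⁻¹ min⁻¹)
    substrate + catalyst intermediate A → catalyst intermediate B (k2 = 76.1 L mol⁻¹ min⁻¹)
    catalyst intermediate B → free catalyst + product (k3 = 21.6 min⁻¹)
    precatalyst → free catalyst (k4 = 0.110 min⁻¹)
    coupling partner → decomposed reagent (k5 = 0.0451 min⁻¹)

- which holds at 1.0 h: what has brought the reaction to rest, or that it has not come to rest (it is still moving / the coupling partner has run out first / no working catalyst is left / all of the substrate has reacted)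
- how much product there is at 1.0 h, in percent of the substrate charged
- amount of product if the flask were left three thousand times as long, in percent of the substrate charged

- the reaction counts as stopped when no species that holds the substrate changes by six tenths of a point or more over the second half of the time
- run time (flask): 1.0 h

**Order of rate.** In this flask partner that decomposes gives no product, and I start from one concentration: [coupling partner] = 0.301 M, where capture per free catalyst runs as fast as release per catalyst intermediate B. The charge stands 3.39 times above it, so while [coupling partner] stays high the round should be near zero order in partner.

**Two ways.** Working catalyst grows from precatalyst, at first along a line of slope 2.64 mM min⁻¹. If I call the partner's use pseudo-first-order, it lasts about 3.25 min, and decomposition takes 14.7% of it. If I call it zero order instead, each catalyst turns 11.8 min⁻¹, reckoned at 0.510 M of partner and 1.19 M of substrate. Along that line the growing catalyst has consumed the partner charge by 8.09 min, and I call this time the race time. The line is a stretch, for the race time is longer than the 6.30 min half-life of precatalyst by step 4 alone. Over it the partner averages 66.7% of its charge, so decomposition takes 24.3%.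

**The cheat.** The two part, and the first cheats: at the charge it lets each catalyst capture 73.1 min⁻¹, above the 21.6 min⁻¹ of release. I commit to the second, which gives 45.4% product. Since 8.09 min is shorter than 1.0 h, I expect the partner to end the reaction and a longer wait to add nothing.

**The result.** The forecast gives the coupling partner has run out first, 46.8% at 1.0 h and 46.8% after a long wait, because “Nothing further can form, so waiting longer changes nothing”. The flask gives the coupling partner has run out first, 46.9% and 46.9%, with 0% of the partner and 53% of the substrate left at 1.00 h. In this flask half of the release turnover is done by 5.37 min, sooner than the 15.4 min half-life of the partner by decomposition alone. Decomposed reagent reads 0.223 M in this flask, beside the 0.248 M from my race time.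

**Less catalyst.** With 0.0060 M of precatalyst, my reckoning gives the neighbour flask a race time of 16.2 min, a loss of 48.6% and 30.8% product. By then the line stands at 10.7 mM of catalyst, above the 6.00 mM charged, so in this neighbour flask the figure is rough. That flask gives 36.4% product and 0.402 M decomposed reagent.

The constants used here were drawn at random within sensible limits; no experiment stands behind them.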